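The trans-decalin is opened at C4–C5 and C9–C10 (ring A and ring B) to an (E,E)-homofarnesyl chain that ends in an (R)-epoxide whose C4 carries two identical CH2OTBS arms. Homolytic epoxide opening by Cp2TiCl (trivalent titanium) then forms both bonds in two 6-endo radical closures, sets C5, C9 and C10 from the single C3 stereocentre, and ends by hydrogen loss from C17 to give the C8=C17 exocyclic alkene. The feature exploited is the head-to-tail match of the quaternary C4, the ring A/ring B fusion and the 8(17)-methylene with a polyene. The precursor is PMB-protected at C12; the C3 hydroxyl is deleted afterwards.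

Key step: step 13

Remark: atoms carry labdane locants (C1–C20) and the target is the ent-labdane (5S,9R,10S) as drawn; a plain phosphonoacetate delivers only one C4 arm, so the olefination reagent carries the second, and the (R)-epoxide needs the D-(−)-tartrate because the free hydroxymethyl lies trans to the chain.

Step 1
Reactants: 1 (2E,6E)-farnesol
Product: 2 (2E,6E)-farnesal
Conditions: MnO2 (activated, excess), CH2Cl2, rt
Reagents that add atoms: none
Why: Activated MnO2 oxidises the allylic alcohol chemoselectively to the enal and should leave the isolated alkenes and the 2E geometry untouched (allylic alcohol oxidation).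

Step 2
Reactants: 2 (2E,6E)-farnesal; 3 methyltriphenylphosphonium bromide
Product: 4 (3E,7E)-4,8,12-trimethyltrideca-1,3,7,11-tetraene
Conditions: 3, n-BuLi, THF, 0 °C; then 2, 0 °C to rt
Reagents that add atoms: methyltriphenylphosphonium bromide (3), C[P+](c1ccccc1)(c1ccccc1)c1ccccc1.[Br-]
Why: Wittig methylenation of the enal carbonyl by the non-stabilised ylide is a 1,2-addition that should leave the 3E alkene as it is.

Step 3
Reactants: 4 (3E,7E)-4,8,12-trimethyltrideca-1,3,7,11-tetraene
Product: 6 (3E,7E)-homofarnesol, via B-homofarnesyl-9-BBN 5 (not isolated)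
Conditions: 9-BBN, THF, 0 °C to rt; then NaOH, H2O2, 0 °C to rt
Reagents that add atoms: hydrogen peroxide, OO; 9-borabicyclo[3.3.1]nonane, B1C2CCCC1CCC2 (its boron and carbon atoms stay only in 5)
Why: Anti-Markovnikov hydroboration–oxidation, in which the bulky borane adds only to the monosubstituted terminal alkene (boron on C1) far faster than to any trisubstituted alkene, gives the one-carbon homologue with both E alkenes intact.

Step 4
Reactants: 6 (3E,7E)-homofarnesol; 7 4-methoxybenzyl chloride
Product: 8 (3E,7E)-homofarnesyl 4-methoxybenzyl ether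
Conditions: NaH, 7, Bu4NI (cat.), THF/DMF, 0 °C to rt
Reagents that add atoms: 4-methoxybenzyl chloride (7), COc1ccc(CCl)cc1
Why: Williamson etherification of the primary alkoxide with the benzylic chloride installs an ether that survives every step up to its oxidative removal.

Step 5
Reactants: 8 (3E,7E)-homofarnesyl 4-methoxybenzyl ether
Product: 10 racemic terminal epoxide 3-[(3E,7E)-10-(4-methoxybenzyloxy)-3,7-dimethyldeca-3,7-dien-1-yl]-2,2-dimethyloxirane, via bromohydrin 9 (not isolated)
Conditions: N-bromosuccinimide, THF/H2O, 0 °C; crude bromohydrin, K2CO3, MeOH, rt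
Reagents that add atoms: water, O; N-bromosuccinimide, O=C1CCC(=O)N1Br (its bromine stays only in 9)
Why: Terminal-selective bromohydrin formation in aqueous THF (bromonium ion at the most exposed trisubstituted alkene, Markovnikov opening by water at the tertiary carbon) followed by intramolecular SN2 closure gives the terminal epoxide, whose racemic stereocentre is destroyed in step 6.

Step 6
Reactants: 10 racemic terminal epoxide
Product: 11 (4E,8E)-11-(4-methoxybenzyloxy)-4,8-dimethylundeca-4,8-dienal
Conditions: H5IO6, THF/Et2O (trace H2O), 0 °C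
Reagents that add atoms: none
Why: Periodic acid hydrolyses the epoxide to the glycol and cleaves it in the same flask (Malaprade glycol cleavage), releasing acetone and the trisnor aldehyde whose carbonyl carbon becomes C3.

Step 7
Reactants: 12 triethyl phosphonoacetate; 13 formaldehyde
Product: 14 ethyl 2-(diethoxyphosphoryl)-3-hydroxypropanoate (racemic)
Conditions: 12 (2 equiv), aq. HCHO (1 equiv, slow addition), K2CO3 (cat.), H2O/THF, 0 °C
Reagents that add atoms: formaldehyde (13), C=O
Why: Base-catalysed aldol-type hydroxymethylation of the doubly activated methylene (the first stage of the known phosphonoacetate/formaldehyde route to 2-(hydroxymethyl)acrylate) should stop at the mono-adduct when formaldehyde is the limiting reagent.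

Step 8
Reactants: 14 ethyl 2-(diethoxyphosphoryl)-3-hydroxypropanoate; 15 tert-butyldimethylsilyl chloride
Product: 16 ethyl 3-(tert-butyldimethylsilyloxy)-2-(diethoxyphosphoryl)propanoate (racemic)
Conditions: 15, imidazole, CH2Cl2, 0 °C to rt
Reagents that add atoms: tert-butyldimethylsilyl chloride (15), CC(C)(C)[Si](C)(C)Cl
Why: Standard imidazole-mediated silylation of a primary alcohol blocks retro-aldol loss of formaldehyde and brings the first CH2OTBS arm into the reagent.

Step 9
Reactants: 11 (4E,8E)-11-(4-methoxybenzyloxy)-4,8-dimethylundeca-4,8-dienal; 16 ethyl 3-(tert-butyldimethylsilyloxy)-2-(diethoxyphosphoryl)propanoate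
Product: 17 ethyl (2E,6E,10E)-2-[(tert-butyldimethylsilyloxy)methyl]-13-(4-methoxybenzyloxy)-6,10-dimethyltrideca-2,6,10-trienoate
Conditions: 16, NaH, THF, 0 °C; then 11, 0 °C to rt
Reagents that add atoms: phosphonate 16, CCOC(=O)C(CO[Si](C)(C)C(C)(C)C)P(=O)(OCC)OCC
Why: Horner–Wadsworth–Emmons olefination with a 2-substituted phosphonoacetate, whose reversible addition and preferred anti-oxaphosphetane should give the 2E enoate (chain trans to CO2Et), the geometry that decides which arm later becomes the free allylic alcohol.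

Step 10
Reactants: 17 ethyl (2E,6E,10E)-enoate
Product: 18 (2Z,6E,10E)-2-[(tert-butyldimethylsilyloxy)methyl]-13-(4-methoxybenzyloxy)-6,10-dimethyltrideca-2,6,10-trien-1-ol (free CH2OH trans to the chain)
Conditions: iBu2AlH, CH2Cl2, −78 °C; aq. potassium sodium tartrate
Reagents that add atoms: none
Why: 1,2-Reduction of the enoate by iBu2AlH at low temperature gives the allylic alcohol with the alkene geometry retained, the silyl and PMB ethers being inert.

Step 11
Reactants: 18 (2Z,6E,10E)-allylic alcohol
Product: 19 [(2S,3R)-2-[(tert-butyldimethylsilyloxy)methyl]-3-[(3E,7E)-10-(4-methoxybenzyloxy)-3,7-dimethyldeca-3,7-dien-1-yl]oxiran-2-yl]methanol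
Conditions: Ti(OiPr)4 (cat.), D-(−)-diethyl tartrate (cat.), tBuOOH (in decane), 4 Å molecular sieves, CH2Cl2, −20 °C
Reagents that add atoms: tert-butyl hydroperoxide, CC(C)(C)OO
Why: Katsuki–Sharpless asymmetric epoxidation touches only the allylic-alcohol alkene, and for a hydroxymethyl trans to the chain (the substrate class of E-2-substituted alk-2-en-1-ols) the D-(−)-tartrate catalyst delivers oxygen to the face that makes C3 R.

Step 12
Reactants: 19 (2S,3R)-epoxy alcohol; 15 tert-butyldimethylsilyl chloride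
Product: 20 (3R)-2,2-bis[(tert-butyldimethylsilyloxy)methyl]-3-[(3E,7E)-10-(4-methoxybenzyloxy)-3,7-dimethyldeca-3,7-dien-1-yl]oxirane
Conditions: 15, imidazole, DMF, rt
Reagents that add atoms: tert-butyldimethylsilyl chloride (15), CC(C)(C)[Si](C)(C)Cl
Why: Base-mild silylation of the remaining primary alcohol (no Payne rearrangement under imidazole) makes the two arms identical, so that C4 is no longer stereogenic and C3 is the only stereocentre.

Step 13
Reactants: 20 (3R)-bis(silyloxymethyl) epoxide
Product: 21 (3R,5S,9R,10S)-18,19-bis(tert-butyldimethylsilyloxy)-12-(4-methoxybenzyloxy)-13,14,15,16-tetranor-ent-labd-8(17)-en-3-ol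
Conditions: Cp2TiCl2 (2.5 equiv), Mn dust (8 equiv), degassed THF, rt, green Cp2TiCl solution added dropwise to dilute 20; then aq. NaH2PO4
Reagents that add atoms: none
Why: Cp2TiCl (trivalent titanium, a one-electron reductant) binds the epoxide oxygen and cleaves the C4–O bond homolytically to the tertiary C4 radical while the oxygen stays on C3 as a titanium alkoxide (Nugent–RajanBabu epoxide opening, in its established use for the radical cyclisation of epoxypolyprenes). Ring A closes by 6-endo-trig attack of C4 on C5 of the C5=C10 alkene and ring B by 6-endo-trig attack of the C10 radical on C9 of the C8=C9 alkene, each closure giving the more substituted tertiary radical. Both closures should run through a chair–chair arrangement with the C3–O bond equatorial, so the single C3 stereocentre fixes the face of C5, and the E geometry of the two alkenes then gives the anti relation of H-5 and the C10 methyl and the equatorial C9 side chain (C5, C9 and C10 are all set here). The tertiary C8 radical is intercepted by a second Cp2TiCl and the resulting alkyl–titanium species loses a hydrogen from the least hindered C17 methyl (β-hydride elimination), which should give the 8(17)-methylene in preference to the endocyclic isomers. The step needs 6-endo over 5-exo closure (secured by the trisubstituted alkenes), cyclisation faster than trapping of the C4 radical (secured by dilution and slow addition of Cp2TiCl) and exocyclic termination (inherent to this reagent). The identical CH2OTBS arms keep C4 stereochemically silent and the non-acidic medium spares the PMB and silyl ethers.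

Step 14
Reactants: 21 bicyclic C3 alcohol; 22 1,1'-thiocarbonyldiimidazole
Product: 23 O-[(3R,5S,9R,10S)-18,19-bis(tert-butyldimethylsilyloxy)-12-(4-methoxybenzyloxy)-13,14,15,16-tetranor-ent-labd-8(17)-en-3-yl] 1H-imidazole-1-carbothioate
Conditions: 22, DMAP (cat.), toluene, 90 °C
Reagents that add atoms: 1,1'-thiocarbonyldiimidazole (22), S=C(n1ccnc1)n1ccnc1
Why: Thioacylation of the secondary alcohol under neutral conditions (first stage of the Barton–McCombie deoxygenation) avoids the alkoxide that could trigger 1,3-silyl migration from the neighbouring CH2OTBS groups.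

Step 15
Reactants: 23 C3 thiocarbonylimidazolide
Product: 24 (5S,9R,10S)-18,19-bis(tert-butyldimethylsilyloxy)-13,14,15,16-tetranor-ent-labd-8(17)-en-12-yl 4-methoxybenzyl ether
Conditions: Bu3SnH, AIBN (cat.), toluene, 110 °C
Reagents that add atoms: none
Why: Barton–McCombie radical deoxygenation (stannyl radical addition to C=S, C3–O fragmentation, hydrogen transfer from Bu3SnH to the secondary C3 radical) turns C3 into CH2 without involving the remote exocyclic alkene or the ring stereocentres.

Step 16
Reactants: 24 C3-deoxy PMB ether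
Product: 25 (5S,9R,10S)-18,19-bis(tert-butyldimethylsilyloxy)-13,14,15,16-tetranor-ent-labd-8(17)-en-12-ol
Conditions: DDQ, CH2Cl2/aq. pH 7 phosphate buffer, 0 °C
Reagents that add atoms: none
Why: Oxidative PMB cleavage by DDQ proceeds through the benzylic oxocarbenium ion, which the buffer water hydrolyses, while silyl ethers and the unactivated exocyclic alkene are inert.

Step 17
Reactants: 25 C12 alcohol
Product: 26 (5S,9R,10S)-18,19-bis(tert-butyldimethylsilyloxy)-13,14,15,16-tetranor-ent-labd-8(17)-en-12-al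
Conditions: Dess–Martin periodinane, CH2Cl2, rt
Reagents that add atoms: none
Why: Dess–Martin oxidation gives the aldehyde under near-neutral conditions, and since the α-carbon C11 is a CH2 no stereocentre can epimerise.

Step 18
Reactants: 26 C12 aldehyde; 27 2-(triphenylphosphoranylidene)propanal
Product: 28 (12E)-18,19-bis(tert-butyldimethylsilyloxy)-15-nor-ent-labda-8(17),12-dien-14-al
Conditions: 27, toluene, 90 °C
Reagents that add atoms: 2-(triphenylphosphoranylidene)propanal (27), CC(C=O)=P(c1ccccc1)(c1ccccc1)c1ccccc1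
Why: Wittig olefination with a stabilised α-methyl formyl ylide is reversible in the addition step and should give the 12E trisubstituted enal (C11 trans to the formyl group).

Step 19
Reactants: 28 (12E)-enal; 3 methyltriphenylphosphonium bromide
Product: 29 (12E)-18,19-bis(tert-butyldimethylsilyloxy)-ent-labda-8(17),12,14-triene
Conditions: 3, n-BuLi, THF, 0 °C; then 28, −78 to 0 °C
Reagents that add atoms: methyltriphenylphosphonium bromide (3), C[P+](c1ccccc1)(c1ccccc1)c1ccccc1.[Br-]
Why: Wittig methylenation of the enal carbonyl (1,2-addition) completes the 12E-configured 12,14-diene without touching the trisubstituted alkene.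

Step 20
Reactants: 29 bis-silyl triene
Product: 30 (12E)-ent-labda-8(17),12,14-triene-18,19-diol
Conditions: Bu4NF, THF, rt to 40 °C
Reagents that add atoms: none
Why: Fluoride-induced desilylation (Si–F bond formation) frees both primary alcohols under conditions to which the diene and the exocyclic alkene are stable.

Step 21
Reactants: 30 triene diol; 31 acetic anhydride
Product: 32 (5S,9R,10S,12E)-ent-labda-8(17),12,14-triene-18,19-diyl diacetate (target)
Conditions: 31, pyridine, DMAP (cat.), CH2Cl2, rt
Reagents that add atoms: acetic anhydride (31), CC(=O)OC(C)=O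
Why: DMAP-catalysed acetylation of the two primary neopentyl-type alcohols gives the diacetate under mild, non-acidic conditions that leave the diene untouched.

Compound list

1 | (2E,6E)-farnesol, (2E,6E)-3,7,11-trimethyldodeca-2,6,10-trien-1-ol | CC(C)=CCC/C(C)=C/CC/C(C)=C/CO | starting material
2 | (2E,6E)-farnesal | CC(C)=CCC/C(C)=C/CC/C(C)=C/C=O | intermediate
3 | methyltriphenylphosphonium bromide | C[P+](c1ccccc1)(c1ccccc1)c1ccccc1.[Br-] | starting material
4 | (3E,7E)-4,8,12-trimethyltrideca-1,3,7,11-tetraene | CC(C)=CCC/C(C)=C/CC/C(C)=C/C=C | intermediate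
5 | 9-[(3E,7E)-4,8,12-trimethyltrideca-3,7,11-trien-1-yl]-9-borabicyclo[3.3.1]nonane | CC(C)=CCC/C(C)=C/CC/C(C)=C/CCB1C2CCCC1CCC2 | intermediate (not isolated)
6 | (3E,7E)-homofarnesol, (3E,7E)-4,8,12-trimethyltrideca-3,7,11-trien-1-ol | CC(C)=CCC/C(C)=C/CC/C(C)=C/CCO | intermediate
7 | 4-methoxybenzyl chloride | COc1ccc(CCl)cc1 | starting material
8 | 1-methoxy-4-({[(3E,7E)-4,8,12-trimethyltrideca-3,7,11-trien-1-yl]oxy}methyl)benzene | COc1ccc(COCC/C=C(\C)CC/C=C(\C)CCC=C(C)C)cc1 | intermediate
9 | (6E,10E)-3-bromo-13-(4-methoxybenzyloxy)-2,6,10-trimethyltrideca-6,10-dien-2-ol (racemic) | COc1ccc(COCC/C=C(\C)CC/C=C(\C)CCC(Br)C(C)(C)O)cc1 | intermediate (not isolated)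
10 | 3-[(3E,7E)-10-(4-methoxybenzyloxy)-3,7-dimethyldeca-3,7-dien-1-yl]-2,2-dimethyloxirane (racemic) | COc1ccc(COCC/C=C(\C)CC/C=C(\C)CCC2OC2(C)C)cc1 | intermediate
11 | (4E,8E)-11-(4-methoxybenzyloxy)-4,8-dimethylundeca-4,8-dienal | COc1ccc(COCC/C=C(\C)CC/C=C(\C)CCC=O)cc1 | intermediate
12 | triethyl phosphonoacetate | CCOC(=O)CP(=O)(OCC)OCC | starting material
13 | formaldehyde | C=O | starting material
14 | ethyl 2-(diethoxyphosphoryl)-3-hydroxypropanoate (racemic) | CCOC(=O)C(CO)P(=O)(OCC)OCC | intermediate
15 | tert-butyldimethylsilyl chloride | CC(C)(C)[Si](C)(C)Cl | starting material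
16 | ethyl 3-(tert-butyldimethylsilyloxy)-2-(diethoxyphosphoryl)propanoate (racemic) | CCOC(=O)C(CO[Si](C)(C)C(C)(C)C)P(=O)(OCC)OCC | intermediate
17 | ethyl (2E,6E,10E)-2-[(tert-butyldimethylsilyloxy)methyl]-13-(4-methoxybenzyloxy)-6,10-dimethyltrideca-2,6,10-trienoate | COc1ccc(COCC/C=C(\C)CC/C=C(\C)CC/C=C(/C(=O)OCC)CO[Si](C)(C)C(C)(C)C)cc1 | intermediate
18 | (2Z,6E,10E)-2-[(tert-butyldimethylsilyloxy)methyl]-13-(4-methoxybenzyloxy)-6,10-dimethyltrideca-2,6,10-trien-1-ol | COc1ccc(COCC/C=C(\C)CC/C=C(\C)CC/C=C(/CO)CO[Si](C)(C)C(C)(C)C)cc1 | intermediate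
19 | [(2S,3R)-2-[(tert-butyldimethylsilyloxy)methyl]-3-[(3E,7E)-10-(4-methoxybenzyloxy)-3,7-dimethyldeca-3,7-dien-1-yl]oxiran-2-yl]methanol | COc1ccc(COCC/C=C(\C)CC/C=C(\C)CC[C@H]2O[C@@]2(CO)CO[Si](C)(C)C(C)(C)C)cc1 | intermediate
20 | (3R)-2,2-bis[(tert-butyldimethylsilyloxy)methyl]-3-[(3E,7E)-10-(4-methoxybenzyloxy)-3,7-dimethyldeca-3,7-dien-1-yl]oxirane | COc1ccc(COCC/C=C(\C)CC/C=C(\C)CC[C@H]2OC2(CO[Si](C)(C)C(C)(C)C)CO[Si](C)(C)C(C)(C)C)cc1 | intermediate (key-step precursor)
21 | (3R,5S,9R,10S)-18,19-bis(tert-butyldimethylsilyloxy)-12-(4-methoxybenzyloxy)-13,14,15,16-tetranor-ent-labd-8(17)-en-3-ol (trans-decalin, equatorial 3-OH) | COc1ccc(COCC[C@@H]2C(=C)CC[C@@H]3C(CO[Si](C)(C)C(C)(C)C)(CO[Si](C)(C)C(C)(C)C)[C@H](O)CC[C@@]23C)cc1 | intermediate (key-step product)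
22 | 1,1'-thiocarbonyldiimidazole | S=C(n1ccnc1)n1ccnc1 | starting material
23 | O-[(3R,5S,9R,10S)-18,19-bis(tert-butyldimethylsilyloxy)-12-(4-methoxybenzyloxy)-13,14,15,16-tetranor-ent-labd-8(17)-en-3-yl] 1H-imidazole-1-carbothioate | COc1ccc(COCC[C@@H]2C(=C)CC[C@@H]3C(CO[Si](C)(C)C(C)(C)C)(CO[Si](C)(C)C(C)(C)C)[C@H](OC(=S)n4ccnc4)CC[C@@]23C)cc1 | intermediate
24 | (5S,9R,10S)-18,19-bis(tert-butyldimethylsilyloxy)-13,14,15,16-tetranor-ent-labd-8(17)-en-12-yl 4-methoxybenzyl ether | COc1ccc(COCC[C@@H]2C(=C)CC[C@@H]3C(CO[Si](C)(C)C(C)(C)C)(CO[Si](C)(C)C(C)(C)C)CCC[C@@]23C)cc1 | intermediate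
25 | (5S,9R,10S)-18,19-bis(tert-butyldimethylsilyloxy)-13,14,15,16-tetranor-ent-labd-8(17)-en-12-ol | OCC[C@@H]1C(=C)CC[C@@H]2C(CO[Si](C)(C)C(C)(C)C)(CO[Si](C)(C)C(C)(C)C)CCC[C@@]12C | intermediate
26 | (5S,9R,10S)-18,19-bis(tert-butyldimethylsilyloxy)-13,14,15,16-tetranor-ent-labd-8(17)-en-12-al | O=CC[C@@H]1C(=C)CC[C@@H]2C(CO[Si](C)(C)C(C)(C)C)(CO[Si](C)(C)C(C)(C)C)CCC[C@@]12C | intermediate
27 | 2-(triphenylphosphoranylidene)propanal | CC(C=O)=P(c1ccccc1)(c1ccccc1)c1ccccc1 | starting material
28 | (5S,9R,10S,12E)-18,19-bis(tert-butyldimethylsilyloxy)-15-nor-ent-labda-8(17),12-dien-14-al | O=C/C(C)=C/C[C@@H]1C(=C)CC[C@@H]2C(CO[Si](C)(C)C(C)(C)C)(CO[Si](C)(C)C(C)(C)C)CCC[C@@]12C | intermediate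
29 | (5S,9R,10S,12E)-18,19-bis(tert-butyldimethylsilyloxy)-ent-labda-8(17),12,14-triene | C=C/C(C)=C/C[C@@H]1C(=C)CC[C@@H]2C(CO[Si](C)(C)C(C)(C)C)(CO[Si](C)(C)C(C)(C)C)CCC[C@@]12C | intermediate
30 | (5S,9R,10S,12E)-ent-labda-8(17),12,14-triene-18,19-diol | C=C/C(C)=C/C[C@@H]1C(=C)CC[C@@H]2C(CO)(CO)CCC[C@@]12C | intermediate
31 | acetic anhydride | CC(=O)OC(C)=O | starting material
32 | (5S,9R,10S,12E)-ent-labda-8(17),12,14-triene-18,19-diyl diacetate | C=C/C(C)=C/C[C@@H]1C(=C)CC[C@@H]2C(COC(C)=O)(COC(C)=O)CCC[C@@]12C | target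

Total step count: 21 (steps 7 and 8 prepare the olefination reagent).
Longest linear sequence: 19 steps (steps 1–6 and 9–21, from farnesol).

Steps most likely to fail

Step 13. The tertiary C4 radical, slowed by its two bulky and inductively withdrawing arms, may be reduced or trapped by titanium before it reaches C5. That would mean deoxygenation back to the alkene, an acyclic alcohol, or a cascade that stops after ring A. The fallback changes the radical precursor itself. Setting out from 19, the silyl group would be removed (Bu4NF, THF) to give the epoxy diol [(3R)-3-[(3E,7E)-10-(4-methoxybenzyloxy)-3,7-dimethyldeca-3,7-dien-1-yl]oxirane-2,2-diyl]dimethanol F1. The two arms would then be tied together (2,2-dimethoxypropane, PPTS, CH2Cl2) as the spiro acetonide (2R)-2-[(3E,7E)-10-(4-methoxybenzyloxy)-3,7-dimethyldeca-3,7-dien-1-yl]-6,6-dimethyl-1,5,7-trioxaspiro[2.5]octane F2. Its compact ring radical should cyclise under Cp2TiCl2/Mn in THF to the 18,19-O-isopropylidene 3-hydroxy bicycle F3. Methanolysis (PPTS, MeOH) would give the 3,18,19-triol F4, and selective silylation of its two primary hydroxyls (TBSCl, imidazole, CH2Cl2, 0 °C) would come back to the route at 21.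

Step 9. The olefination may give poor E/Z control, or the phosphonate anion may lose silanolate by β-elimination; either would erode the geometric purity on which the enantiomeric purity of the epoxide depends. The fallback is a Morita–Baylis–Hillman route whose geometry is set by an allylic transposition.
- Setting out from 11, reaction with methyl acrylate and DABCO would give the racemic adduct methyl (6E,10E)-3-hydroxy-13-(4-methoxybenzyloxy)-6,10-dimethyl-2-methylidenetrideca-6,10-dienoate F5.
- Acetylation (Ac2O, DMAP) would give its acetate F6.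
- DABCO-catalysed 1,3-acetoxy shift in refluxing THF would give methyl (2E,6E,10E)-2-(acetoxymethyl)-13-(4-methoxybenzyloxy)-6,10-dimethyltrideca-2,6,10-trienoate F7.
- Mild methanolysis (K2CO3, MeOH, 0 °C) would give the hydroxymethyl enoate F8.
- Silylation (TBSCl, imidazole) would give the methyl ester analogue of 17, F9.
- Reduction with iBu2AlH would come back to the route at 18.

Step 14. Thioacylation of the C3 hydroxyl, which is flanked by the fully substituted C4, may stall, and forcing it under basic conditions risks silyl migration. The fallback is an ionic deoxygenation through the ketone. Setting out from 21, Dess–Martin oxidation would give the 3-ketone F10. Condensation with TsNHNH2 in MeOH at 60 °C would give the tosylhydrazone F11. Reduction with catecholborane in CHCl3 and then NaOAc·3H2O at reflux (Caglioti-type tosylhydrazone reduction) would come back to the route at 24.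

Further compounds

F1 | step 13 | [(3R)-3-[(3E,7E)-10-(4-methoxybenzyloxy)-3,7-dimethyldeca-3,7-dien-1-yl]oxirane-2,2-diyl]dimethanol | COc1ccc(COCC/C=C(\C)CC/C=C(\C)CC[C@H]2OC2(CO)CO)cc1
F2 | step 13 | (2R)-2-[(3E,7E)-10-(4-methoxybenzyloxy)-3,7-dimethyldeca-3,7-dien-1-yl]-6,6-dimethyl-1,5,7-trioxaspiro[2.5]octane | COc1ccc(COCC/C=C(\C)CC/C=C(\C)CC[C@H]2OC23COC(C)(C)OC3)cc1
F3 | step 13 | (3R,5S,9R,10S)-18,19-O-isopropylidene-12-(4-methoxybenzyloxy)-13,14,15,16-tetranor-ent-labd-8(17)-ene-3,18,19-triol | COc1ccc(COCC[C@@H]2C(=C)CC[C@@H]3C4(COC(C)(C)OC4)[C@H](O)CC[C@@]23C)cc1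
F4 | step 13 | (3R,5S,9R,10S)-12-(4-methoxybenzyloxy)-13,14,15,16-tetranor-ent-labd-8(17)-ene-3,18,19-triol | COc1ccc(COCC[C@@H]2C(=C)CC[C@@H]3C(CO)(CO)[C@H](O)CC[C@@]23C)cc1
F5 | step 9 | methyl (6E,10E)-3-hydroxy-13-(4-methoxybenzyloxy)-6,10-dimethyl-2-methylidenetrideca-6,10-dienoate (racemic) | COc1ccc(COCC/C=C(\C)CC/C=C(\C)CCC(O)C(=C)C(=O)OC)cc1
F6 | step 9 | methyl (6E,10E)-3-acetoxy-13-(4-methoxybenzyloxy)-6,10-dimethyl-2-methylidenetrideca-6,10-dienoate (racemic) | COc1ccc(COCC/C=C(\C)CC/C=C(\C)CCC(OC(C)=O)C(=C)C(=O)OC)cc1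
F7 | step 9 | methyl (2E,6E,10E)-2-(acetoxymethyl)-13-(4-methoxybenzyloxy)-6,10-dimethyltrideca-2,6,10-trienoate | COc1ccc(COCC/C=C(\C)CC/C=C(\C)CC/C=C(/C(=O)OC)COC(C)=O)cc1
F8 | step 9 | methyl (2E,6E,10E)-2-(hydroxymethyl)-13-(4-methoxybenzyloxy)-6,10-dimethyltrideca-2,6,10-trienoate | COc1ccc(COCC/C=C(\C)CC/C=C(\C)CC/C=C(/C(=O)OC)CO)cc1
F9 | step 9 | methyl (2E,6E,10E)-2-[(tert-butyldimethylsilyloxy)methyl]-13-(4-methoxybenzyloxy)-6,10-dimethyltrideca-2,6,10-trienoate | COc1ccc(COCC/C=C(\C)CC/C=C(\C)CC/C=C(/C(=O)OC)CO[Si](C)(C)C(C)(C)C)cc1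
F10 | step 14 | (5S,9R,10S)-18,19-bis(tert-butyldimethylsilyloxy)-12-(4-methoxybenzyloxy)-13,14,15,16-tetranor-ent-labd-8(17)-en-3-one | COc1ccc(COCC[C@@H]2C(=C)CC[C@@H]3C(CO[Si](C)(C)C(C)(C)C)(CO[Si](C)(C)C(C)(C)C)C(=O)CC[C@@]23C)cc1
F11 | step 14 | 4-methylbenzenesulfonohydrazone of ketone F10 | COc1ccc(COCC[C@@H]2C(=C)CC[C@@H]3C(CO[Si](C)(C)C(C)(C)C)(CO[Si](C)(C)C(C)(C)C)C(=NNS(=O)(=O)c4ccc(C)cc4)CC[C@@]23C)cc1
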